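**Retrosynthetic overview**
1. Target 19 ⇐ 17 by allylic C–H oxidation of the C15 methyl group (last step, late oxidation as in the biosynthesis).
2. 17 ⇐ 15 by C6–C7 ring closure: intramolecular Nozaki–Hiyama–Kishi allylation of the Z-enal by the 2-(bromomethyl)enoate closes the ten-membered ring, and the resulting alkoxide closes the γ-lactone in the same flask.
3. 15 ⇐ dialdehyde 12 + methyl acrylate (Morita–Baylis–Hillman, then SN2′ bromination); 12 ⇐ bis-silyl ether 11 by a double Swern oxidation.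
4. 11 ⇐ diol 9 (Sharpless epoxidation, acetylation) ⇐ E-alkylidene lactone 8 (i-Bu2AlH); the lactone's two oxygens become the two acetoxy groups.
5. 8 ⇐ aldol condensation of (S)-lactone 5 (L-glutamic acid pool) with nerol-derived aldehyde 3. Ring order: epoxide, then ten-membered carbocycle, then γ-lactone.

Assumption: macrocyclic compounds are named with germacrane numbering (ring C1–C10, acrylate unit C11–C13, C14 on C10, C15 on C4), and the same locants are used for the corresponding atoms of open-chain precursors.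

**Route**

Step 1
Reactants: 1 nerol [(2Z)-3,7-dimethylocta-2,6-dien-1-ol]
Product: 2 neryl triethylsilyl ether [(2Z)-3,7-dimethyl-1-(triethylsilyloxy)octa-2,6-diene]
Conditions: Et3SiCl, imidazole, CH2Cl2, 0 °C to rt
Reagents that add atoms: chlorotriethylsilane, CC[Si](Cl)(CC)CC
Why: Silyl ether formation on a primary allylic alcohol, chosen because a primary Et3Si ether survives base, hydride and epoxidation and is later turned directly into the aldehyde under Swern conditions; no stereocentre is formed and the Z olefin is untouched.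

Step 2
Reactants: 2 neryl triethylsilyl ether
Product: 3 (4Z)-4-methyl-6-(triethylsilyloxy)hex-4-enal
Conditions: O3 (1 equiv), CH2Cl2, −78 °C, Sudan Red 7B end-point; then PPh3, −78 °C to rt
Reagents that add atoms: ozone, O=[O+][O-]
Why: Chemoselective ozonolysis, in which the remote electron-rich trisubstituted olefin reacts faster than the olefin deactivated by the allylic silyloxy group, so the Z-trisubstituted C4=C5 unit is kept.

Step 3
Reactants: 4 (5S)-5-(hydroxymethyl)dihydrofuran-2(3H)-one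
Product: 5 (5S)-5-[(triethylsilyloxy)methyl]dihydrofuran-2(3H)-one
Conditions: Et3SiCl, imidazole, CH2Cl2, 0 °C to rt
Reagents that add atoms: chlorotriethylsilane, CC[Si](Cl)(CC)CC
Why: Silyl ether formation that masks the future C7 carbinol as a group oxidisable later without a separate deprotection; the C8 stereocentre from the chiral pool is not touched.

Step 4
Reactants: 5 (5S)-5-[(triethylsilyloxy)methyl]dihydrofuran-2(3H)-one; 3 (4Z)-4-methyl-6-(triethylsilyloxy)hex-4-enal
Product: 8 (3E,5S)-3-[(4Z)-4-methyl-6-(triethylsilyloxy)hex-4-en-1-ylidene]-5-[(triethylsilyloxy)methyl]dihydrofuran-2(3H)-one, via aldol adduct 6 (not isolated), via aldol mesylate 7 (not isolated)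
Conditions: LiN(i-Pr)2, THF, −78 °C; add 3; then MsCl, −78 to 0 °C; then DBU, rt
Reagents that add atoms: none
Why: Aldol condensation (lithium enolate aldol, mesylation, E1cB elimination) gives the thermodynamically favoured E-alkylidene lactone, which fixes C14 trans to C2 and C9 cis to C2 as the later cis-epoxide needs, while C8 stays untouched.

Step 5
Reactants: 8 (3E,5S)-3-[(4Z)-4-methyl-6-(triethylsilyloxy)hex-4-en-1-ylidene]-5-[(triethylsilyloxy)methyl]dihydrofuran-2(3H)-one
Product: 9 (2E,6Z)-2-[(2S)-2-hydroxy-3-(triethylsilyloxy)propyl]-6-methyl-8-(triethylsilyloxy)octa-2,6-dien-1-ol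
Conditions: i-Bu2AlH (4 equiv), CH2Cl2, −78 to 0 °C; aq. KNaC4H4O6 work-up
Reagents that add atoms: none
Why: 1,2-Reduction of the conjugated lactone by i-Bu2AlH gives the allylic C14 alcohol and the secondary C8 alcohol without breaking the C8–O bond, so C8 keeps its configuration and both olefin geometries and silyl ethers survive.

Step 6
Reactants: 9 (2E,6Z)-2-[(2S)-2-hydroxy-3-(triethylsilyloxy)propyl]-6-methyl-8-(triethylsilyloxy)octa-2,6-dien-1-ol
Product: 11 [(2R,3R)-2-[(2S)-2-acetoxy-3-(triethylsilyloxy)propyl]-3-[(3Z)-3-methyl-5-(triethylsilyloxy)pent-3-en-1-yl]oxiran-2-yl]methyl acetate, via epoxy diol 10 (not isolated)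
Conditions: Ti(Oi-Pr)4 (10 mol %), D-(−)-diethyl tartrate (12 mol %), t-BuOOH (1.2 equiv), 4 Å MS, CH2Cl2, −20 °C; then Ac2O, Et3N, DMAP, 0 °C
Reagents that add atoms: tert-butyl hydroperoxide, CC(C)(C)OO; acetic anhydride, CC(=O)OC(C)=O
Why: Sharpless asymmetric epoxidation with in situ acetylation, in which the D-(−)-tartrate catalyst delivers oxygen under reagent control to the face giving the (1R,10R)-epoxide, only the olefin with a free allylic hydroxyl reacts, and both hydroxyls are then acetylated in the same flask.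

Step 7
Reactants: 11 [(2R,3R)-2-[(2S)-2-acetoxy-3-(triethylsilyloxy)propyl]-3-[(3Z)-3-methyl-5-(triethylsilyloxy)pent-3-en-1-yl]oxiran-2-yl]methyl acetate
Product: 12 [(2R,3R)-2-[(2S)-2-acetoxy-3-oxopropyl]-3-[(3Z)-3-methyl-5-oxopent-3-en-1-yl]oxiran-2-yl]methyl acetate
Conditions: (COCl)2, DMSO, CH2Cl2, −78 to −30 °C; then Et3N, −78 to 0 °C
Reagents that add atoms: none
Why: Swern oxidation applied directly to primary triethylsilyl ethers, where chlorodimethylsulfonium chloride exchanges both Et3Si groups for alkoxysulfonium groups and Et3N then gives the Z-enal and the α-acetoxy aldehyde in one operation, the low temperature protecting the Z geometry and the C8 centre.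

Step 8
Reactants: 12 [(2R,3R)-2-[(2S)-2-acetoxy-3-oxopropyl]-3-[(3Z)-3-methyl-5-oxopent-3-en-1-yl]oxiran-2-yl]methyl acetate; 13 methyl acrylate
Product: 14 methyl 2-[(2S)-2-acetoxy-3-[(2R,3R)-2-(acetoxymethyl)-3-[(3Z)-3-methyl-5-oxopent-3-en-1-yl]oxiran-2-yl]-1-hydroxypropyl]prop-2-enoate (both C7 epimers)
Conditions: methyl acrylate (excess), DABCO (1 equiv), rt
Reagents that add atoms: none
Why: Morita–Baylis–Hillman reaction, in which the amine-acrylate zwitterion adds only to the unconjugated, acetoxy-activated aldehyde and not to the β,β-disubstituted enal; the new carbinol centre forms as a mixture that is erased in the next step.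

Step 9
Reactants: 14 methyl 2-[(2S)-2-acetoxy-3-[(2R,3R)-2-(acetoxymethyl)-3-[(3Z)-3-methyl-5-oxopent-3-en-1-yl]oxiran-2-yl]-1-hydroxypropyl]prop-2-enoate
Product: 15 methyl (2Z,4S)-4-acetoxy-5-[(2R,3R)-2-(acetoxymethyl)-3-[(3Z)-3-methyl-5-oxopent-3-en-1-yl]oxiran-2-yl]-2-(bromomethyl)pent-2-enoate
Conditions: NBS, Me2S, CH2Cl2, −20 to 0 °C
Reagents that add atoms: N-bromosuccinimide, O=C1CCC(=O)N1Br
Why: SN2′ bromination of the Baylis–Hillman alcohol after Corey–Kim-type activation, bromide attacking the terminal methylene so that both carbinol epimers converge on the conjugated enoate with C8 trans to the ester.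

Step 10
Reactants: 15 methyl (2Z,4S)-4-acetoxy-5-[(2R,3R)-2-(acetoxymethyl)-3-[(3Z)-3-methyl-5-oxopent-3-en-1-yl]oxiran-2-yl]-2-(bromomethyl)pent-2-enoate
Product: 17 (1R,4Z,6R,7R,8S,10R)-8,14-diacetoxy-1,10-epoxygermacra-4,11(13)-dien-12,6-olide, via hydroxy ester 16 (not isolated)
Conditions: CrCl2 (10 equiv), THF, rt, slow addition to 2 mM; aq. NH4Cl
Reagents that add atoms: none
Why: Intramolecular Nozaki–Hiyama–Kishi allylation in which the equilibrating allylchromium adds through C7 to the tethered Z-enal in a cyclic six-membered transition state, the C6–C7 bond forming anti to the outward-pointing C8 acetoxy group (allylic-strain-minimised conformer) and the cis olefin plus cis epoxide of the tether favouring the anti (6,7-trans) adduct, whose chromium alkoxide then attacks the ester to close the trans-fused α-methylene lactone.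

Step 11
Reactants: 17 (1R,4Z,6R,7R,8S,10R)-8,14-diacetoxy-1,10-epoxygermacra-4,11(13)-dien-12,6-olide
Product: 19 (1R,4E,6R,7R,8S,10R)-8,14-diacetoxy-1,10-epoxy-15-oxogermacra-4,11(13)-dien-12,6-olide (the target), via 15-hydroxy lactone 18 (not isolated)
Conditions: SeO2 (0.5 equiv), t-BuOOH (3 equiv), CH2Cl2, rt; then MnO2 (excess) added to the same flask, rt
Reagents that add atoms: selenium dioxide, O=[Se]=O; tert-butyl hydroperoxide, CC(C)(C)OO
Why: Riley allylic oxidation (ene reaction, then [2,3]-sigmatropic shift) attacks the only electron-rich olefin at the methyl group trans to C6 and returns the C4=C5 bond with the oxidised carbon trans to C6, and MnO2 takes the allylic alcohol on to the enal without touching the epoxide, acetates or methylene lactone.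

**Compound list**
1 | nerol, (2Z)-3,7-dimethylocta-2,6-dien-1-ol | CC(C)=CCC/C(C)=C\CO | starting material
2 | neryl triethylsilyl ether | CC(C)=CCC/C(C)=C\CO[Si](CC)(CC)CC | intermediate
3 | (4Z)-4-methyl-6-(triethylsilyloxy)hex-4-enal | O=CCC/C(C)=C\CO[Si](CC)(CC)CC | intermediate
4 | (5S)-5-(hydroxymethyl)dihydrofuran-2(3H)-one | O=C1CC[C@@H](CO)O1 | starting material
5 | (5S)-5-[(triethylsilyloxy)methyl]dihydrofuran-2(3H)-one | O=C1CC[C@@H](CO[Si](CC)(CC)CC)O1 | intermediate
6 | aldol adduct, (5S)-3-[(4Z)-1-hydroxy-4-methyl-6-(triethylsilyloxy)hex-4-en-1-yl]-5-[(triethylsilyloxy)methyl]dihydrofuran-2(3H)-one, mixture at the two new centres | O=C1O[C@H](CO[Si](CC)(CC)CC)CC1C(O)CC/C(C)=C\CO[Si](CC)(CC)CC | intermediate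
7 | aldol mesylate, methanesulfonate of 6 | O=C1O[C@H](CO[Si](CC)(CC)CC)CC1C(OS(C)(=O)=O)CC/C(C)=C\CO[Si](CC)(CC)CC | intermediate
8 | (3E,5S)-3-[(4Z)-4-methyl-6-(triethylsilyloxy)hex-4-en-1-ylidene]-5-[(triethylsilyloxy)methyl]dihydrofuran-2(3H)-one | O=C1O[C@H](CO[Si](CC)(CC)CC)C/C1=C\CC/C(C)=C\CO[Si](CC)(CC)CC | intermediate
9 | (2E,6Z)-2-[(2S)-2-hydroxy-3-(triethylsilyloxy)propyl]-6-methyl-8-(triethylsilyloxy)octa-2,6-dien-1-ol | OC/C(=C/CC/C(C)=C\CO[Si](CC)(CC)CC)C[C@H](O)CO[Si](CC)(CC)CC | intermediate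
10 | epoxy diol, [(2R,3R)-2-[(2S)-2-hydroxy-3-(triethylsilyloxy)propyl]-3-[(3Z)-3-methyl-5-(triethylsilyloxy)pent-3-en-1-yl]oxiran-2-yl]methanol | OC[C@@]1(C[C@H](O)CO[Si](CC)(CC)CC)O[C@@H]1CC/C(C)=C\CO[Si](CC)(CC)CC | intermediate
11 | [(2R,3R)-2-[(2S)-2-acetoxy-3-(triethylsilyloxy)propyl]-3-[(3Z)-3-methyl-5-(triethylsilyloxy)pent-3-en-1-yl]oxiran-2-yl]methyl acetate | CC(=O)OC[C@@]1(C[C@H](OC(C)=O)CO[Si](CC)(CC)CC)O[C@@H]1CC/C(C)=C\CO[Si](CC)(CC)CC | intermediate
12 | [(2R,3R)-2-[(2S)-2-acetoxy-3-oxopropyl]-3-[(3Z)-3-methyl-5-oxopent-3-en-1-yl]oxiran-2-yl]methyl acetate | CC(=O)OC[C@@]1(C[C@H](OC(C)=O)C=O)O[C@@H]1CC/C(C)=C\C=O | intermediate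
13 | methyl acrylate | C=CC(=O)OC | starting material
14 | methyl 2-[(2S)-2-acetoxy-3-[(2R,3R)-2-(acetoxymethyl)-3-[(3Z)-3-methyl-5-oxopent-3-en-1-yl]oxiran-2-yl]-1-hydroxypropyl]prop-2-enoate, both C7 epimers | CC(=O)OC[C@@]1(C[C@H](OC(C)=O)C(O)C(=C)C(=O)OC)O[C@@H]1CC/C(C)=C\C=O | intermediate
15 | methyl (2Z,4S)-4-acetoxy-5-[(2R,3R)-2-(acetoxymethyl)-3-[(3Z)-3-methyl-5-oxopent-3-en-1-yl]oxiran-2-yl]-2-(bromomethyl)pent-2-enoate | CC(=O)OC[C@@]1(C[C@H](OC(C)=O)/C=C(\CBr)C(=O)OC)O[C@@H]1CC/C(C)=C\C=O | intermediate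
16 | hydroxy ester, methyl (1R,4Z,6R,7S,8S,10R)-8,14-diacetoxy-1,10-epoxy-6-hydroxygermacra-4,11(13)-dien-12-oate | COC(=O)C(=C)[C@H]1[C@H](O)/C=C(/C)CC[C@H]2O[C@@]2(COC(C)=O)C[C@@H]1OC(C)=O | intermediate
17 | (1R,4Z,6R,7R,8S,10R)-8,14-diacetoxy-1,10-epoxygermacra-4,11(13)-dien-12,6-olide | C=C1C(=O)O[C@@H]2/C=C(/C)CC[C@H]3O[C@@]3(COC(C)=O)C[C@H](OC(C)=O)[C@@H]12 | intermediate
18 | 15-hydroxy lactone, (1R,4E,6R,7R,8S,10R)-8,14-diacetoxy-1,10-epoxy-15-hydroxygermacra-4,11(13)-dien-12,6-olide | C=C1C(=O)O[C@@H]2/C=C(/CO)CC[C@H]3O[C@@]3(COC(C)=O)C[C@H](OC(C)=O)[C@@H]12 | intermediate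
19 | (1R,4E,6R,7R,8S,10R)-8,14-diacetoxy-1,10-epoxy-15-oxogermacra-4,11(13)-dien-12,6-olide (CNP0211286.1) | C=C1C(=O)O[C@@H]2/C=C(/C=O)CC[C@H]3O[C@@]3(COC(C)=O)C[C@H](OC(C)=O)[C@@H]12 | target

**Step count and risks**
Total steps: 11. Longest linear sequence: 10 (steps 1, 2, 4–11 from nerol).

Most likely to fail, step 10 (macrocyclisation). The ten-membered closure may give the wrong C6/C7 relationship, and the allylchromium may lose the C8 acetate by 1,4-elimination. The fallback sets out from 14 and returns at 17. Acetylation (Ac2O, pyridine, DMAP) gives the Baylis–Hillman acetate F2. Pd(PPh3)4 (zerovalent palladium, catalytic) ionises it, and InI (monovalent indium) in THF at high dilution turns the π-allyl complex into an allylindium. This closes the same C6–C7 bond through hydroxy ester 16 and lactonises to 17 without an allylic bromide or a chromium reagent. The different metal gives a second chance at the 6,7-trans adduct, whose selectivity would have to be re-established.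

Second, step 8 (Baylis–Hillman on the α-acetoxy aldehyde). The amine may epimerise C8, move the acetyl group to the new hydroxyl, or isomerise the Z-enal. The fallback sets out from 12 and returns at 15. A Horner–Wadsworth–Emmons olefination with methyl 2-(dimethoxyphosphoryl)-3-hydroxypropanoate (LiCl, i-Pr2NEt, MeCN, 0 °C) reacts only at the saturated aldehyde and gives the 2-(hydroxymethyl)enoate F1. An Appel reaction (CBr4, PPh3, CH2Cl2, 0 °C) converts F1 into bromide 15.

Third, step 11 (late C–H oxidation). The olefin is deactivated by the lactone oxygen, and ring methylene oxidation or acid damage to the epoxide can compete. The fallback moves the oxidation ahead of ring closure; it sets out from 11 and returns at 18.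
- SeO2/t-BuOOH on 11, whose only olefin carries the methyl group trans to C6, gives the 15-hydroxy bis-silyl ether F3.
- t-BuMe2SiCl and imidazole give the 15-silyl ether F4.
- The Swern conditions of step 7 oxidise only the two triethylsilyl ethers and give dialdehyde F5.
- Methyl acrylate and DABCO give the Baylis–Hillman adduct F6.
- NBS and Me2S give the allylic bromide F7.
- CrCl2 at high dilution closes the ring to the hydroxy ester F8, which lactonises to the silylated macrolactone F9.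
- HF·pyridine in THF frees the 15-hydroxy lactone 18, and MnO2 takes it to 19 as in the second half of step 11.

**Further compounds**
F1 | step 8 | methyl (2E,4S)-4-acetoxy-5-[(2R,3R)-2-(acetoxymethyl)-3-[(3Z)-3-methyl-5-oxopent-3-en-1-yl]oxiran-2-yl]-2-(hydroxymethyl)pent-2-enoate | CC(=O)OC[C@@]1(C[C@H](OC(C)=O)/C=C(\CO)C(=O)OC)O[C@@H]1CC/C(C)=C\C=O
F2 | step 10 | methyl 2-[(2S)-1,2-diacetoxy-3-[(2R,3R)-2-(acetoxymethyl)-3-[(3Z)-3-methyl-5-oxopent-3-en-1-yl]oxiran-2-yl]propyl]prop-2-enoate | CC(=O)OC[C@@]1(C[C@H](OC(C)=O)C(OC(C)=O)C(=C)C(=O)OC)O[C@@H]1CC/C(C)=C\C=O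
F3 | step 11 | [(2R,3R)-2-[(2S)-2-acetoxy-3-(triethylsilyloxy)propyl]-3-[(3E)-3-(hydroxymethyl)-5-(triethylsilyloxy)pent-3-en-1-yl]oxiran-2-yl]methyl acetate | CC(=O)OC[C@@]1(C[C@H](OC(C)=O)CO[Si](CC)(CC)CC)O[C@@H]1CC/C(CO)=C\CO[Si](CC)(CC)CC
F4 | step 11 | tert-butyldimethylsilyl ether of F3 at the C15 hydroxyl | CC(=O)OC[C@@]1(C[C@H](OC(C)=O)CO[Si](CC)(CC)CC)O[C@@H]1CC/C(CO[Si](C)(C)C(C)(C)C)=C\CO[Si](CC)(CC)CC
F5 | step 11 | [(2R,3R)-2-[(2S)-2-acetoxy-3-oxopropyl]-3-[(3E)-3-[(tert-butyldimethylsilyloxy)methyl]-5-oxopent-3-en-1-yl]oxiran-2-yl]methyl acetate | CC(=O)OC[C@@]1(C[C@H](OC(C)=O)C=O)O[C@@H]1CC/C(CO[Si](C)(C)C(C)(C)C)=C\C=O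
F6 | step 11 | Baylis–Hillman adduct of F5 with methyl acrylate, both C7 epimers | CC(=O)OC[C@@]1(C[C@H](OC(C)=O)C(O)C(=C)C(=O)OC)O[C@@H]1CC/C(CO[Si](C)(C)C(C)(C)C)=C\C=O
F7 | step 11 | methyl (2Z,4S)-4-acetoxy-5-[(2R,3R)-2-(acetoxymethyl)-3-[(3E)-3-[(tert-butyldimethylsilyloxy)methyl]-5-oxopent-3-en-1-yl]oxiran-2-yl]-2-(bromomethyl)pent-2-enoate | CC(=O)OC[C@@]1(C[C@H](OC(C)=O)/C=C(\CBr)C(=O)OC)O[C@@H]1CC/C(CO[Si](C)(C)C(C)(C)C)=C\C=O
F8 | step 11 | methyl (1R,4E,6R,7S,8S,10R)-8,14-diacetoxy-15-(tert-butyldimethylsilyloxy)-1,10-epoxy-6-hydroxygermacra-4,11(13)-dien-12-oate | COC(=O)C(=C)[C@H]1[C@H](O)/C=C(/CO[Si](C)(C)C(C)(C)C)CC[C@H]2O[C@@]2(COC(C)=O)C[C@@H]1OC(C)=O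
F9 | step 11 | (1R,4E,6R,7R,8S,10R)-8,14-diacetoxy-15-(tert-butyldimethylsilyloxy)-1,10-epoxygermacra-4,11(13)-dien-12,6-olide | C=C1C(=O)O[C@@H]2/C=C(/CO[Si](C)(C)C(C)(C)C)CC[C@H]3O[C@@]3(COC(C)=O)C[C@H](OC(C)=O)[C@@H]12
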